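(The constants used here were chosen freely; the result is computed.)

The ratio of X to Q charged was 0.200, so I asked how many turnovers each X could make in the time.

    X + D ⇌ J + E (K1 = 0.43, k1 = 0.57 M⁻¹ s⁻¹)
    Q + J → G + X (k2 = 0.76 M⁻¹ s⁻¹)
    2 Q → Q2 (k3 = 0.016 M⁻¹ s⁻¹)
    L ⇌ G, rate k4*(cs4 - [G]) while solid is left; crystals form when [G] > cs4 (cs4 = 0.27 M, k4 = 4.9 s⁻¹)

Q 0.31 M; D 0.620 M; X 62 mM; time 6.0 s; volume of the second phase over the first 0.50

- percentages count the Q that a species holds: one Q2 counts as two
- G is meant together with its L
- for a step with 2 of a species take k times the square, and two of it per event
- in the second phase: D, E; everything else is in the first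
- charges count per volume of the first phase; a concentration in a rate is the amount of a species over the volume of its own phase; every rate counts per litre of the first phase
- solid, in amounts per volume of the solution: L
- run time (flask): 6.0 s

1. how much G and L together there is at 6.0 s, in percent of the Q charged
2. the change that raises the amount of G and L together at 6.0 s, in percent of the Q charged most ("none" if none brings more than 2 percentage points) (ash / maple / larch / none)
3. amount of G and L together at 6.0 s, in percent of the Q charged, after ash

- ash: doubling the amount of D, all else as stated
- maple: doubling the solubility in step 4, all else as stated
- larch: doubling the dissolution coefficient of step 4, all else as stated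

D sat in the second phase, so its own concentration was its charge over 0.50, and by the forward rate of step 1 X had a half-life of 0.98 s. J in step 2 had a longer one, 2.9 s, so I counted the turnovers on step 2. One X held as J, with Q at its charge, turned over 1.41 times in 6.0 s. Multiplied by the ratio, this gave the full-duty yield, the fraction of the Q charged that becomes G if every X stands as J and Q stays at its charge: 28.3%.

But step 3 gave Q a half-life of 101 s, so I dropped it. Saturation lay at 87.1% of the Q charged, above the full-duty yield, so I expected no solid and no gain from maple or larch. Ash left the full-duty yield unchanged, so I reckoned it through J's share. Forward step 1 against step 2 gave J 75.0% of the catalyst after a lag of 1.06 s. So I committed to 17.5%, and to 21.8% after ash, leaving out the back step.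

The forecast gave 13.8%, lower than mine, named ash at 17.4%, and held that “[G] stays far below 0.27 M, so no solid forms”.

The simulation gave 13.8%, with ash best at 17.4%, a gain of 3.7 percentage points, while maple brought 0 points. The simulated answer moved by 5 points with X at 36.4 mM or 92.2 mM, the other amounts and the time held. This flask reached 0.488 of its full-duty yield. The neighbour flask, charged with 0.15 M of X, had a full-duty yield of 68.4%; it gave 26.4%, which is 0.386 of that yield, with J at 49.1% of its catalyst at 6.00 s.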